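The readings were generated by integration with constants of no real substance.

Count every amount as a fraction of the solid substrate charged, which is the limiting reagent, at 0.020 M against 0.0500 M of coupling partner.

| flask | solid substrate | coupling partner | scavenger | temperature | remark | time |
|---|---|---|---|---|---|---|
| dawn | 0.013 M | 0.050 M | 0.024 M | 108 °C | run made earlier |  |
| dusk | 0.030 M | 0.050 M | 0.024 M | 124 °C | run made earlier |  |
| theta | 0.020 M | 0.0500 M | 0.0240 M | 115 °C |  | 2.0 min |
| eta | 0.020 M | 0.0500 M | 0.0240 M |  | at 130 °C until 1.0 min, from then on at 100 °C | 2.0 min |
| gamma | 0.020 M | 0.0500 M | 0.0240 M | 100 °C |  | 2.0 min |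
| alpha | 0.020 M | 0.0500 M | 0.0240 M | 130 °C |  | 2.0 min |

| run | time / s | product / % | solid substrate / % |
|---|---|---|---|
| dawn | 15.0 | 0.8 | 86.4 |
| dawn | 30.0 | 5.0 | 73.5 |
| dawn | 40.0 | 8.9 | 65.6 |
| dawn | 60.0 | 17.3 | 48.9 |
| dawn | 80.0 | 26.1 | 33.5 |
| dawn | 90.0 | 31.2 | 26.7 |
| dusk | 10.0 | 0.4 | 96.4 |
| dusk | 20.0 | 2.6 | 91.6 |
| dusk | 25.0 | 4.1 | 90.4 |
| dusk | 40.0 | 6.8 | 84.9 |
| dusk | 50.0 | 8.6 | 80.8 |
| dusk | 60.0 | 12.1 | 77.6 |

(readings scatter by 0.5 percentage points)

- amounts and yields of released group count idle adduct too
- given per volume of solution although it is solid: solid substrate
- steps under discussion: starting material + released group <-> idle adduct; scavenger + released group -> scavenged by-product; solid substrate <-> starting material; starting material + coupling partner <-> product + released group; released group -> by-product carried off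
- at the start none of the solid substrate is in solution
- what has only dissolved of solid substrate counts as not reacted

1. the flask that comes out highest in amount of product, in percent of the solid substrate charged, or "all alike" when all lie within 1.5 percentage points (theta / eta / gamma / alpha / all alike)
2. product at the end, in percent of the solid substrate charged, theta
3. product at the end, in percent of the solid substrate charged, eta
4. product at the end, in percent of the solid substrate charged, gamma
5. product at the end, in percent of the solid substrate charged, alpha

First turn the earlier runs into a current of solid entering solution. In the dawn run 73.3% of the charge has left the solid by 90.0 s, a current of 1.06 × 10⁻⁴ M/s. In the dusk run, hotter and with a larger charge, 22.4% has left by 60.0 s, a current of 1.12 × 10⁻⁴ M/s. As a reading, then, the current is about 1.09 × 10⁻⁴ M/s. My own reckoning for a charge of 0.020 M after 2.0 min gives 65.4% as the dissolved share, the current times the time over the charge.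

Now two people argue. The first says the flask is a pipe: the two runs, which differ in temperature and in charge, show nearly the same current, so the share is common to the flasks, product follows it, and no flask stands out.

The second answers from the same table. At 90.0 s the dawn run holds 31.2% of product against 73.3% dissolved, so dissolved material waits in solution, and the wait can depend on temperature.

The forecast takes this side: “Dissolved starting material then converts pseudo-first-order”. Its dissolved share is 69 %, mine 65.4%. It gives 25% for gamma, 33% for eta, 41% for theta and 51% for alpha, so alpha comes out highest.

The simulation gives 24.7% for gamma, 32.0% for eta, 36.1% for theta and 45.0% for alpha.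

    starting material + released group ⇌ idle adduct, settled at all times (K = 140 /M, ΔH = −25.0 kJ/mol)
    scavenger + released group → scavenged by-product (k = 1.50 /M/s, Ea = 62.0 kJ/mol)
    solid substrate ⇌ starting material, rate k3*(cs3 - [starting material]) while solid is left; crystals form when [starting material] > cs3 (solubility = 18.0 mM, k = 0.00710 /s)
    starting material + coupling partner ⇌ product + released group (K = 0.740, k = 0.220 /M/s, Ea = 52.0 kJ/mol, ΔH = −90.0 kJ/mol)
    released group → by-product carried off (k = 0.00300 /s, Ea = 113 kJ/mol)
    (constants at 100 °C)

So alpha is highest, the flasks spread over 20 percentage points, the second speaker wins, and the forecast stands 6 points high on alpha. In eta the solid stood at 65.7% at the change of temperature and 36.7% at the end, so 63.3% had dissolved against the reckoned 65.4%, while the coupling step ran on what was in solution, ending with starting material at 27.5% and product at 32.0%. The first speaker's view holds at 20.0 min, with gamma at 99.3% and alpha at >99.9%. The neighbour of eta with 0.0080 M of solid substrate has a reckoned share of 163% and a reckoned emptying time of 73.4 s, and at 2.00 min that flask holds solid substrate at 0% and product at 69.3%.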